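**The budget.** If a charge of nucleophile is to bring the electrophile just to the level asked, I must first know what that level costs in nucleophile.

electrophile 0.050 M; protic impurity 0.0100 M; time 50 min

1. the equivalents of nucleophile at which the part of the electrophile that has reacted at 50 min is just 50%

**The oddity.** The impurity's constant, 0.0554 L mol⁻¹ s⁻¹, is larger than the electrophile's 0.0453 L mol⁻¹ s⁻¹, yet at the start step 3 runs at just 0.245 of the rate of step 1. These fit because c(protic impurity) is 0.0100 M against 0.050 M for c(electrophile). In the ratio of the two rates c(nucleophile) cancels, and time drops out with it.

**The toll.** Setting the side step aside, the fraction of impurity left is therefore the fraction of electrophile left, raised to the power k3/k1, 1.22. At 50% this gives a toll of 0.114 equiv, out of 0.200 equiv of impurity charged; by the toll I mean the equivalents of nucleophile the impurity has taken when a given part of the electrophile has reacted.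

**My bracket.** Adding 50% of an equivalent for the target gave me 0.614 equiv, with no nucleophile counted as held by the acid set free. With one more nucleophile held by each acid set free, the sum was 1.11 equiv. I got no single number.

**The forecast.** It gave 0.73 equiv, inside my bracket, on the ground that the nucleophile is “nearly used up around 50 % conversion”.

**The run.** electrophile + nucleophile → acid set free + target (k1 = 0.0453 L mol⁻¹ s⁻¹); nucleophile + acid set free ⇌ protonated nucleophile, settled at all times (K2 = 378 L mol⁻¹); nucleophile + protic impurity → quenched reagent (k3 = 0.0554 L mol⁻¹ s⁻¹); crystals ⇌ target, rate k4*(cs4 - [target]) while solid is left; crystals form when [target] > cs4 (cs4 = 33 mM, k4 = 0.0144 s⁻¹); electrophile + acid set free → side product (k5 = 0.00162 L mol⁻¹ s⁻¹)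

The flask needs 0.743 equiv. In that flask, 3.16% of the charged nucleophile was still free at 50.0 min. Stopped after half the time, the same flask had used 42.4% of its electrophile, and the toll at that level reckons to 0.0981 equiv.

(The numbers of this flask are those of an exercise, and the outcome is calculated.)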